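**Retrosynthetic overview**

1. Endgame: target 30 ⇐ keto acid 28 (ring C still a trimethyl ether; the para-dimethoxy pair is oxidised to the quinone and reduced to the hydroquinone) ⇐ keto aldehyde 27.
2. Key disconnection (target numbered as a 1-tetralone): the C1–C8a bond (ketone carbon to arene) is cut and C1 is reconnected to Cα, the CH2 next to the carboxyl carbon: 27 ⇐ monocyclic 2-(alkoxymethylidene)cyclohexanone 23. Forward, the aryllithium at C8a adds across the ring to the ketone and the bridged aldol is cleaved by retro-aldol reaction, so ring B closes while the carbocycle opens into the side chain.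
3. Enabling feature: quaternary C4 carries both the arene (C4a/C8a, C8a being the only free arene position) and the chain Cβ–Cα–CO2H, and C1 is the ketone. Joining Cα to C1 gives a six-membered ring C1–C2–C3–C4–Cβ–Cα whose C1/Cα/carboxyl carbon form a cleavable β-dicarbonyl unit and whose aryl group on C4 lies 1,4 across from C1.
4. 23 ⇐ enone 19 (iodination, reductive formylation, O-alkylation) ⇐ δ-lactone 16 (MeLi, oxidation, aldol condensation) ⇐ lactone 14 (reduction, regioselective re-lactonisation). C3 is set by rhodium-catalysed asymmetric addition to 5,6-dihydro-2H-pyran-2-one, C4 by α-arylation then methylation anti to the isopropenyl group.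
5. Order of rings: ring C is bought as an arene (isopropylated, brominated) → temporary lactone → temporary cyclohexanone → ring B in the key step.

Key step: step 14

Remark: locants C1–C8a, Cα and Cβ in the Why lines refer to the target numbered as a 1-tetralone; compound names use their own locants; Ar = 2,3,5-trimethoxy-4-(propan-2-yl)phenyl, ArI = 2-iodo-3,5,6-trimethoxy-4-(propan-2-yl)phenyl; compounds 1, 2, 8 and 9 are taken as commercial.

**Route**

Step 1
Reactants: 1 1,2,4-trimethoxybenzene; 2 acetone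
Product: 4 2-(2,3,6-trimethoxyphenyl)propan-2-ol, via aryllithium 3 (not isolated)
Conditions: n-BuLi, THF, 0 °C to rt; then 2, −78 °C to rt; H2O
Reagents that add atoms: none
Why: Directed ortho-metalation should take place at the position flanked by two methoxy groups, and the aryllithium adds to the ketone.

Step 2
Reactants: 4 2-(2,3,6-trimethoxyphenyl)propan-2-ol
Product: 5 1,2,4-trimethoxy-3-(propan-2-yl)benzene
Conditions: Et3SiH, CF3CO2H, CH2Cl2, 0 °C to rt
Reagents that add atoms: none
Why: Ionic hydrogenation, in which the tertiary benzylic cation stabilised by two ortho methoxy groups is reduced by the silane.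

Step 3
Reactants: 5 1,2,4-trimethoxy-3-(propan-2-yl)benzene
Product: 7 1-bromo-2,3,5-trimethoxy-4-(propan-2-yl)benzene, via aryllithium 6 (not isolated)
Conditions: n-BuLi, TMEDA, Et2O, 0 °C to rt; then BrCH2CH2Br, −78 °C to rt
Reagents that add atoms: 1,2-dibromoethane, BrCCBr
Why: Directed ortho-metalation should favour H-6 (ortho to one methoxy group and meta to two more) over H-5 (para to a methoxy group), and the aryllithium is brominated by the vicinal dibromide.

Step 4
Reactants: 8 5,6-dihydro-2H-pyran-2-one; 9 potassium trifluoro(prop-1-en-2-yl)borate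
Product: 10 (4R)-4-(prop-1-en-2-yl)oxan-2-one
Conditions: [Rh(cod)2]BF4 (3 mol%), (R)-BINAP, toluene/H2O, 100 °C
Reagents that add atoms: none
Why: Hayashi–Miyaura reaction (rhodium-catalysed asymmetric 1,4-addition of an alkenylboron reagent to an unsaturated lactone), with the ligand enantiomer chosen by analogy with aryl additions to this lactone so that the future C3 is set as (R) in 10.

Step 5
Reactants: 10 (4R)-4-(prop-1-en-2-yl)oxan-2-one; 7 1-bromo-2,3,5-trimethoxy-4-(propan-2-yl)benzene
Product: 12 (3R,4R)-3-Ar-4-(prop-1-en-2-yl)oxan-2-one, via zinc enolate 11 (not isolated)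
Conditions: LiN(SiMe3)2, THF, −78 °C; ZnCl2, −78 °C to rt; Pd(dba)2 (5 mol%), P(t-Bu)3, 7, rt to 50 °C
Reagents that add atoms: none
Why: Palladium-catalysed α-arylation of a Reformatsky-type lactone zinc enolate (Negishi-type coupling), expected to give the trans isomer, whose new centre is reset in step 6.

Step 6
Reactants: 12 (3R,4R)-3-Ar-4-(prop-1-en-2-yl)oxan-2-one
Product: 14 (3S,4S)-3-Ar-3-methyl-4-(prop-1-en-2-yl)oxan-2-one, via lithium enolate 13 (not isolated)
Conditions: LiN(i-Pr)2, THF, −78 °C; MeI, DMPU, −78 to −20 °C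
Reagents that add atoms: iodomethane, CI
Why: Enolate alkylation, in which the planar aryl-stabilised enolate is methylated anti to the neighbouring isopropenyl group, setting the quaternary centre (future C4) with methyl trans and aryl cis to isopropenyl.

Step 7
Reactants: 14 (3S,4S)-3-Ar-3-methyl-4-(prop-1-en-2-yl)oxan-2-one
Product: 15 (2S,3S)-2-Ar-2-methyl-3-(prop-1-en-2-yl)pentane-1,5-diol
Conditions: LiAlH4, THF, 0 °C to rt
Reagents that add atoms: none
Why: Hydride reduction of the lactone to the 1,5-diol, which leaves both stereocentres untouched.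

Step 8
Reactants: 15 (2S,3S)-2-Ar-2-methyl-3-(prop-1-en-2-yl)pentane-1,5-diol
Product: 16 (4S,5S)-5-Ar-5-methyl-4-(prop-1-en-2-yl)oxan-2-one
Conditions: TEMPO (10 mol%), PhI(OAc)2, CH2Cl2, rt
Reagents that add atoms: none
Why: Oxoammonium-mediated oxidative lactonisation is selective for the unhindered primary alcohol over the neopentyl one, so the carbonyl is moved to the carbon that becomes C1.

Step 9
Reactants: 16 (4S,5S)-5-Ar-5-methyl-4-(prop-1-en-2-yl)oxan-2-one
Product: 17 (4S,5S)-5-Ar-6-hydroxy-5-methyl-4-(prop-1-en-2-yl)hexan-2-one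
Conditions: MeLi (1.1 equiv), THF, −78 °C; H2O
Reagents that add atoms: methyllithium, [Li]C
Why: Mono-addition of an organolithium to a δ-lactone should stop at the hydroxy ketone stage at low temperature (the product is in equilibrium with its cyclic hemiketal).

Step 10
Reactants: 17 (4S,5S)-5-Ar-6-hydroxy-5-methyl-4-(prop-1-en-2-yl)hexan-2-one
Product: 19 (4S,5S)-4-Ar-4-methyl-5-(prop-1-en-2-yl)cyclohex-2-en-1-one, via keto aldehyde 18 (not isolated)
Conditions: Dess–Martin periodinane, CH2Cl2, rt; then KOH (0.2 equiv), MeOH, 40 °C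
Reagents that add atoms: none
Why: Alcohol oxidation gives a non-enolisable α-quaternary aldehyde, and intramolecular aldol condensation of the methyl ketone can then only close the six-membered enone.

Step 11
Reactants: 19 (4S,5S)-4-Ar-4-methyl-5-(prop-1-en-2-yl)cyclohex-2-en-1-one
Product: 20 (4S,5S)-4-ArI-4-methyl-5-(prop-1-en-2-yl)cyclohex-2-en-1-one
Conditions: N-iodosuccinimide, CF3CO2H (cat.), MeCN, 0 °C
Reagents that add atoms: N-iodosuccinimide, O=C1CCC(=O)N1I
Why: Electrophilic aromatic iodination at the only free arene position (para and ortho to methoxy groups), the enone and the 1,1-disubstituted alkene being less nucleophilic than the trimethoxyarene.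

Step 12
Reactants: 20 (4S,5S)-4-ArI-4-methyl-5-(prop-1-en-2-yl)cyclohex-2-en-1-one
Product: 22 (2Z,4S,5S)-4-ArI-2-(hydroxymethylidene)-4-methyl-5-(prop-1-en-2-yl)cyclohexan-1-one, via lithium enolate 21 (not isolated)
Conditions: LiBH(s-Bu)3, THF, −78 °C; then HCO2CH2CF3, −78 to 0 °C; 1 M HCl work-up
Reagents that add atoms: 2,2,2-trifluoroethyl formate, O=COCC(F)(F)F
Why: Conjugate hydride reduction of the β-unsubstituted cyclohexenone gives the regiodefined enolate, which is C-formylated (crossed Claisen condensation) at the carbon that becomes Cα.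

Step 13
Reactants: 22 (2Z,4S,5S)-4-ArI-2-(hydroxymethylidene)-4-methyl-5-(prop-1-en-2-yl)cyclohexan-1-one
Product: 23 (2E,4S,5S)-4-ArI-4-methyl-2-[(propan-2-yloxy)methylidene]-5-(prop-1-en-2-yl)cyclohexan-1-one
Conditions: 2-iodopropane, K2CO3, acetone, reflux
Reagents that add atoms: 2-iodopropane, CC(C)I
Why: O-alkylation of the hydroxymethylidene ketone gives a vinylogous ester, which removes the acidic proton between the two carbonyl groups before the organolithium step.

Step 14
Reactants: 23 (2E,4S,5S)-4-ArI-4-methyl-2-[(propan-2-yloxy)methylidene]-5-(prop-1-en-2-yl)cyclohexan-1-one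
Product: 27 3-[(1S,2S)-5,7,8-trimethoxy-1-methyl-4-oxo-6-(propan-2-yl)-2-(prop-1-en-2-yl)-1,2,3,4-tetrahydronaphthalen-1-yl]propanal, via aryllithium 24 (not isolated), via bridged lithium alkoxide 25 (not isolated), via bridged hydroxy aldehyde 26 (not isolated)
Conditions: t-BuLi (2.1 equiv), THF/Et2O, −100 to −40 °C; then 1 M HCl, THF, 0 °C to rt
Reagents that add atoms: water, O
Why: Iodine–lithium exchange (faster than carbonyl attack by t-BuLi at −100 °C) gives aryllithium 24, whose carbanion carbon (future C8a) adds 1,2 to the ring ketone (future C1) lying 1,4 across the cyclohexanone ring, the aryl group being axial on the quaternary carbon because it is cis to the equatorial isopropenyl group, to give the benzobicyclo[2.2.2]octene alkoxide 25. Ring B is thereby closed by a 6-exo-trig carbonyl addition (Parham cyclization; 1,2-addition of organolithiums to alkoxymethylidene ketones is the closest known reaction type). Acidic work-up hydrolyses the enol ether to β-hydroxy aldehyde 26, which cannot dehydrate because its carbinol carbon is a bridgehead and should instead undergo retro-aldol cleavage of the C1–Cα bond, driven by release of the bicyclic strain and formation of the conjugated aryl ketone, so the ring that carried the stereocentres opens into the 3-oxopropyl chain. No new stereocentre survives: C4 (quaternary) and C3 (not α to a carbonyl) pass through unchanged, and the carbinol and formyl-bearing centres of 25 and 26 are destroyed in the fragmentation. The step needs 1,2- rather than 1,4-addition (hard aryllithium, enol-ether β-carbon pointing away from the aryl group), addition rather than proton transfer from the CH2 α to the ketone (low temperature, intramolecular delivery, no proton between two carbonyls), and prompt oxidation of 27 in step 15 before it can re-close by aldol reaction.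

Step 15
Reactants: 27 3-[(1S,2S)-5,7,8-trimethoxy-1-methyl-4-oxo-6-(propan-2-yl)-2-(prop-1-en-2-yl)-1,2,3,4-tetrahydronaphthalen-1-yl]propanal
Product: 28 3-[(1S,2S)-5,7,8-trimethoxy-1-methyl-4-oxo-6-(propan-2-yl)-2-(prop-1-en-2-yl)-1,2,3,4-tetrahydronaphthalen-1-yl]propanoic acid
Conditions: NaClO2, NaH2PO4, 2-methylbut-2-ene, t-BuOH/H2O, 0 °C to rt
Reagents that add atoms: sodium chlorite, [Na+].[O-]Cl=O
Why: Pinnick oxidation of the aldehyde, with the hypochlorite scavenger protecting the isopropenyl group and the arene being fully substituted.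

Step 16
Reactants: 28 3-[(1S,2S)-5,7,8-trimethoxy-1-methyl-4-oxo-6-(propan-2-yl)-2-(prop-1-en-2-yl)-1,2,3,4-tetrahydronaphthalen-1-yl]propanoic acid
Product: 30 3-[(1S,2S)-5,8-dihydroxy-7-methoxy-1-methyl-4-oxo-6-(propan-2-yl)-2-(prop-1-en-2-yl)-1,2,3,4-tetrahydronaphthalen-1-yl]propanoic acid, via quinone 29 (not isolated)
Conditions: (NH4)2Ce(NO3)6, MeCN/H2O, 0 °C; then Na2S2O4, H2O/EtOAc, rt
Reagents that add atoms: water, O
Why: Oxidative demethylation of the para-dimethoxy pair should give the 2-methoxy-1,4-benzoquinone (the third methoxy group is kept as a vinylogous ester) and dithionite reduces it to the hydroquinone, so both phenols are freed without acid, which would cyclise the isopropenyl group onto the neighbouring phenol.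

**Compound list**

1 | 1,2,4-trimethoxybenzene | COc1ccc(OC)c(OC)c1 | starting material
2 | acetone | CC(C)=O | starting material
3 | (2,3,6-trimethoxyphenyl)lithium | [Li]c1c(OC)ccc(OC)c1OC | intermediate
4 | 2-(2,3,6-trimethoxyphenyl)propan-2-ol | COc1ccc(OC)c(C(C)(C)O)c1OC | intermediate
5 | 1,2,4-trimethoxy-3-(propan-2-yl)benzene | COc1ccc(OC)c(C(C)C)c1OC | intermediate
6 | [2,3,5-trimethoxy-4-(propan-2-yl)phenyl]lithium | [Li]c1cc(OC)c(C(C)C)c(OC)c1OC | intermediate
7 | 1-bromo-2,3,5-trimethoxy-4-(propan-2-yl)benzene | Brc1cc(OC)c(C(C)C)c(OC)c1OC | intermediate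
8 | 5,6-dihydro-2H-pyran-2-one | O=C1C=CCCO1 | starting material
9 | potassium trifluoro(prop-1-en-2-yl)borate | [K+].C=C(C)[B-](F)(F)F | starting material
10 | (4R)-4-(prop-1-en-2-yl)oxan-2-one | O=C1C[C@H](C(C)=C)CCO1 | intermediate
11 | chlorozinc enolate of 10 | Cl[Zn]OC1=C[C@H](C(C)=C)CCO1 | intermediate
12 | (3R,4R)-4-(prop-1-en-2-yl)-3-[2,3,5-trimethoxy-4-(propan-2-yl)phenyl]oxan-2-one (aryl trans to isopropenyl) | O=C1[C@@H](c2cc(OC)c(C(C)C)c(OC)c2OC)[C@H](C(C)=C)CCO1 | intermediate
13 | lithium enolate of 12 | [Li]OC1=C(c2cc(OC)c(C(C)C)c(OC)c2OC)[C@H](C(C)=C)CCO1 | intermediate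
14 | (3S,4S)-3-methyl-4-(prop-1-en-2-yl)-3-[2,3,5-trimethoxy-4-(propan-2-yl)phenyl]oxan-2-one (aryl cis to isopropenyl) | O=C1[C@](C)(c2cc(OC)c(C(C)C)c(OC)c2OC)[C@H](C(C)=C)CCO1 | intermediate
15 | (2S,3S)-2-methyl-3-(prop-1-en-2-yl)-2-[2,3,5-trimethoxy-4-(propan-2-yl)phenyl]pentane-1,5-diol | OC[C@](C)(c1cc(OC)c(C(C)C)c(OC)c1OC)[C@H](C(C)=C)CCO | intermediate
16 | (4S,5S)-5-methyl-4-(prop-1-en-2-yl)-5-[2,3,5-trimethoxy-4-(propan-2-yl)phenyl]oxan-2-one | O=C1C[C@@H](C(C)=C)[C@@](C)(c2cc(OC)c(C(C)C)c(OC)c2OC)CO1 | intermediate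
17 | (4S,5S)-6-hydroxy-5-methyl-4-(prop-1-en-2-yl)-5-[2,3,5-trimethoxy-4-(propan-2-yl)phenyl]hexan-2-one | CC(=O)C[C@@H](C(C)=C)[C@@](C)(c1cc(OC)c(C(C)C)c(OC)c1OC)CO | intermediate
18 | (2S,3S)-2-methyl-5-oxo-3-(prop-1-en-2-yl)-2-[2,3,5-trimethoxy-4-(propan-2-yl)phenyl]hexanal | CC(=O)C[C@@H](C(C)=C)[C@@](C)(c1cc(OC)c(C(C)C)c(OC)c1OC)C=O | intermediate
19 | (4S,5S)-4-methyl-5-(prop-1-en-2-yl)-4-[2,3,5-trimethoxy-4-(propan-2-yl)phenyl]cyclohex-2-en-1-one | O=C1C[C@@H](C(C)=C)[C@@](C)(c2cc(OC)c(C(C)C)c(OC)c2OC)C=C1 | intermediate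
20 | (4S,5S)-4-[2-iodo-3,5,6-trimethoxy-4-(propan-2-yl)phenyl]-4-methyl-5-(prop-1-en-2-yl)cyclohex-2-en-1-one | O=C1C[C@@H](C(C)=C)[C@@](C)(c2c(I)c(OC)c(C(C)C)c(OC)c2OC)C=C1 | intermediate
21 | lithium enolate from 1,4-reduction of 20 (enolate double bond towards the future Cα) | [Li]OC1=CC[C@](C)(c2c(I)c(OC)c(C(C)C)c(OC)c2OC)[C@H](C(C)=C)C1 | intermediate
22 | (2Z,4S,5S)-2-(hydroxymethylidene)-4-[2-iodo-3,5,6-trimethoxy-4-(propan-2-yl)phenyl]-4-methyl-5-(prop-1-en-2-yl)cyclohexan-1-one | O/C=C1\C(=O)C[C@@H](C(C)=C)[C@@](C)(c2c(I)c(OC)c(C(C)C)c(OC)c2OC)C1 | intermediate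
23 | (2E,4S,5S)-4-[2-iodo-3,5,6-trimethoxy-4-(propan-2-yl)phenyl]-4-methyl-2-[(propan-2-yloxy)methylidene]-5-(prop-1-en-2-yl)cyclohexan-1-one | CC(C)O/C=C1/C(=O)C[C@@H](C(C)=C)[C@@](C)(c2c(I)c(OC)c(C(C)C)c(OC)c2OC)C1 | intermediate
24 | aryllithium from 23 (lithium in place of iodine) | CC(C)O/C=C1/C(=O)C[C@@H](C(C)=C)[C@@](C)(c2c([Li])c(OC)c(C(C)C)c(OC)c2OC)C1 | intermediate
25 | lithium alkoxide of the 1,4-ethano-bridged tetralin-1-ol (benzobicyclo[2.2.2]octene; bridgeheads are the carbinol carbon and the methyl-bearing quaternary carbon; isopropenyl on the two-carbon bridge syn to the arene; (E)-isopropoxymethylidene on the other bridge next to the carbinol carbon) | [Li]O[C@]12C[C@@H](C(C)=C)[C@](C)(C\C1=C/OC(C)C)c3c2c(OC)c(C(C)C)c(OC)c3OC | intermediate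
26 | bridged β-hydroxy aldehyde from hydrolysis of 25 (formyl on the bridge carbon next to the carbinol carbon, both epimers) | O[C@]12C[C@@H](C(C)=C)[C@](C)(CC1C=O)c3c2c(OC)c(C(C)C)c(OC)c3OC | intermediate
27 | 3-[(1S,2S)-5,7,8-trimethoxy-1-methyl-4-oxo-6-(propan-2-yl)-2-(prop-1-en-2-yl)-1,2,3,4-tetrahydronaphthalen-1-yl]propanal | C=C(C)[C@@H]1CC(=O)c2c(OC)c(C(C)C)c(OC)c(OC)c2[C@@]1(C)CCC=O | intermediate
28 | 3-[(1S,2S)-5,7,8-trimethoxy-1-methyl-4-oxo-6-(propan-2-yl)-2-(prop-1-en-2-yl)-1,2,3,4-tetrahydronaphthalen-1-yl]propanoic acid | C=C(C)[C@@H]1CC(=O)c2c(OC)c(C(C)C)c(OC)c(OC)c2[C@@]1(C)CCC(=O)O | intermediate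
29 | 3-[(1S,2S)-7-methoxy-1-methyl-4,5,8-trioxo-6-(propan-2-yl)-2-(prop-1-en-2-yl)-1,2,3,4,5,8-hexahydronaphthalen-1-yl]propanoic acid | C=C(C)[C@@H]1CC(=O)C2=C([C@@]1(C)CCC(=O)O)C(=O)C(OC)=C(C(C)C)C2=O | intermediate
30 | 3-[(1S,2S)-5,8-dihydroxy-7-methoxy-1-methyl-4-oxo-6-(propan-2-yl)-2-(prop-1-en-2-yl)-1,2,3,4-tetrahydronaphthalen-1-yl]propanoic acid | C=C(C)[C@@H]1CC(=O)c2c(O)c(C(C)C)c(OC)c(O)c2[C@@]1(C)CCC(=O)O | target

Total step count: 16. Longest linear sequence: 15 steps (steps 1–3, then 5–16).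

**Steps most likely to fail**

Step 14. The aryllithium may be quenched by proton transfer from the CH2 group α to the ketone, or the boat-like approach needed for the transannular addition may be too costly; the keto aldehyde may also re-close by aldol reaction before it is oxidised. The fallback closes ring B on an open chain and sets out from lactone 16, coming back at keto acid 28. Aminolysis of 16 with MeNH(OMe)·HCl and AlMe3 should give the hydroxy Weinreb amide F1, and Dess–Martin oxidation the aldehyde F2. Wittig reaction with methyl (triphenylphosphoranylidene)acetate gives the enoate F3, conjugate reduction with [(Ph3P)CuH]6 the saturated ester F4, and LiOH the acid F5. N-Iodosuccinimide then gives the aryl iodide F6. With t-BuLi (3.1 equiv, −78 °C) the aryllithium should undergo Parham cyclization onto the Weinreb amide, the lithium carboxylate being inert, to give 28.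

Step 5. Reductive elimination may be slow at the hindered lactone α-carbon with an ortho-methoxyaryl partner, and the lactone enolate may open to a ketene on warming. The fallback reverses the polarity of the coupling; it sets out from lactone 10 and aryllithium 6 and comes back at 12. Bromination of the enolate of 10 (LiN(SiMe3)2, then N-bromosuccinimide) gives the bromo lactone F7; transmetalation of 6 with ZnCl2 gives the arylzinc chloride F8; a nickel-catalysed Negishi coupling (NiCl2(dme), 4,4′-di-tert-butyl-2,2′-bipyridine, THF/DMA, rt) of F7 with F8 should give 12.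

Step 3. Metalation may also remove H-5, so that site selectivity is poor. The fallback blocks that position; it sets out from 5 and comes back at 7. N-Bromosuccinimide brominates 5 at its most nucleophilic position to give the bromide F9; bromine–lithium exchange (n-BuLi) and Me3SiCl give the arylsilane F10; the single remaining ring hydrogen is then metalated (n-BuLi, TMEDA) and brominated with BrCH2CH2Br to give the bromo silane F11; protodesilylation with CF3CO2H gives 7.

**Further compounds**

F1 | step 14 | (3S,4S)-5-hydroxy-N-methoxy-N,4-dimethyl-3-(prop-1-en-2-yl)-4-[2,3,5-trimethoxy-4-(propan-2-yl)phenyl]pentanamide | CON(C)C(=O)C[C@@H](C(C)=C)[C@@](C)(c1cc(OC)c(C(C)C)c(OC)c1OC)CO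
F2 | step 14 | (3S,4S)-N-methoxy-N,4-dimethyl-5-oxo-3-(prop-1-en-2-yl)-4-[2,3,5-trimethoxy-4-(propan-2-yl)phenyl]pentanamide | CON(C)C(=O)C[C@@H](C(C)=C)[C@@](C)(c1cc(OC)c(C(C)C)c(OC)c1OC)C=O
F3 | step 14 | methyl (2E,4S,5S)-7-[methoxy(methyl)amino]-4-methyl-7-oxo-5-(prop-1-en-2-yl)-4-[2,3,5-trimethoxy-4-(propan-2-yl)phenyl]hept-2-enoate | CON(C)C(=O)C[C@@H](C(C)=C)[C@@](C)(c1cc(OC)c(C(C)C)c(OC)c1OC)/C=C/C(=O)OC
F4 | step 14 | methyl (4S,5S)-7-[methoxy(methyl)amino]-4-methyl-7-oxo-5-(prop-1-en-2-yl)-4-[2,3,5-trimethoxy-4-(propan-2-yl)phenyl]heptanoate | CON(C)C(=O)C[C@@H](C(C)=C)[C@@](C)(c1cc(OC)c(C(C)C)c(OC)c1OC)CCC(=O)OC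
F5 | step 14 | (4S,5S)-7-[methoxy(methyl)amino]-4-methyl-7-oxo-5-(prop-1-en-2-yl)-4-[2,3,5-trimethoxy-4-(propan-2-yl)phenyl]heptanoic acid | CON(C)C(=O)C[C@@H](C(C)=C)[C@@](C)(c1cc(OC)c(C(C)C)c(OC)c1OC)CCC(=O)O
F6 | step 14 | (4S,5S)-4-[2-iodo-3,5,6-trimethoxy-4-(propan-2-yl)phenyl]-7-[methoxy(methyl)amino]-4-methyl-7-oxo-5-(prop-1-en-2-yl)heptanoic acid | CON(C)C(=O)C[C@@H](C(C)=C)[C@@](C)(c1c(I)c(OC)c(C(C)C)c(OC)c1OC)CCC(=O)O
F7 | step 5 | (4S)-3-bromo-4-(prop-1-en-2-yl)oxan-2-one (both epimers at C3) | O=C1C(Br)[C@H](C(C)=C)CCO1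
F8 | step 5 | chloro[2,3,5-trimethoxy-4-(propan-2-yl)phenyl]zinc | Cl[Zn]c1cc(OC)c(C(C)C)c(OC)c1OC
F9 | step 3 | 1-bromo-2,4,5-trimethoxy-3-(propan-2-yl)benzene | COc1cc(Br)c(OC)c(C(C)C)c1OC
F10 | step 3 | trimethyl[2,4,5-trimethoxy-3-(propan-2-yl)phenyl]silane | COc1cc([Si](C)(C)C)c(OC)c(C(C)C)c1OC
F11 | step 3 | [2-bromo-3,4,6-trimethoxy-5-(propan-2-yl)phenyl]trimethylsilane | COc1c(Br)c([Si](C)(C)C)c(OC)c(C(C)C)c1OC
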